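**Plan**

- Retrosynthesis: the hydroquinone is unmasked last from its dimethyl ether (through the quinone) and the C5' hydroxyl from a silyl ether. The C1'–C2' bond (benzylic carbon to alkene) and the C3'–CH3 bond are then cut together, giving 2,5-dimethoxy-3-methylbenzyl chloride, Me3Al and an (S)-homopropargylic silyl ether. Its C4'–C5' bond is cut to (2E,6E)-farnesal and an allenylboronate.
- Forward: farnesal is propargylated and silylated (2 steps); the arene is formylated, methylated, reduced and chlorinated (4 steps); the two fragments and a methyl group are joined in one pot; three steps unmask the target. No ring is formed, since the benzene ring is bought.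
- Enabling feature: counting from the benzylic carbon C1', C2'=C3' is an E-trisubstituted alkene with the C3' methyl cis to C1' and C3' two carbons from the C5' oxygen. This is the pattern left when CH3 and a metal add syn across a terminal alkyne that is homopropargylic to that oxygen.
- Stereochemistry: the only stereocentre, C5' (S), comes from catalyst-controlled Si-face propargylation of farnesal. The 6'E and 10'E alkenes are bought with farnesal. The 2'E alkene comes from syn carbometalation and a geometry-retaining coupling.

Key step: step 7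

Assumption: the side chain is numbered from the benzylic carbon C1', and (2E,6E)-farnesal is taken as the isomerically pure commercial aldehyde.
Assumption: the sense of induction in step 1 follows the chair model for BINOL-phosphoric-acid-catalysed allenylboration, in which the (R)-acid exposes the Re face of aryl and alkenyl aldehydes; the (S)-acid is therefore specified for the (S)-carbinol (CIP order at C5': O > C6' alkenyl > C4' methylene > H).

**Route**

Step 1
Reactants: 1 (2E,6E)-farnesal; 2 allenylboronic acid pinacol ester
Product: 4 (4S,5E,9E)-6,10,14-trimethylpentadeca-5,9,13-trien-1-yn-4-ol, via O-pinacolboryl ether 3 (not isolated)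
Conditions: (S)-3,3'-bis(2,4,6-triisopropylphenyl)-1,1'-binaphthyl-2,2'-diyl hydrogen phosphate (10 mol%), 4 Å MS, toluene, 0 °C; then aq. NaHCO3
Reagents that add atoms: none
Why: Brønsted-acid-catalysed asymmetric allenylboration, in which the phosphoric acid hydrogen-bonds to a boronate oxygen and the formyl hydrogen and the allenyl γ-carbon is delivered through a closed six-membered chair transition state (SE2'), so that the homopropargylic rather than the allenic carbinol forms and the (S)-catalyst should expose the Si face of the aldehyde to set C5' as S.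

Step 2
Reactants: 4 (4S,5E,9E)-6,10,14-trimethylpentadeca-5,9,13-trien-1-yn-4-ol
Product: 5 tert-butyldimethyl{[(4S,5E,9E)-6,10,14-trimethylpentadeca-5,9,13-trien-1-yn-4-yl]oxy}silane
Conditions: TBSCl, imidazole, DMF, rt
Reagents that add atoms: tert-butyldimethylsilyl chloride, CC(C)(C)[Si](C)(C)Cl
Why: Standard imidazole-promoted silylation of a secondary alcohol, which masks the hydroxyl against Me3Al and the nickel coupling without touching the stereocentre.

Step 3
Reactants: 6 4-methoxy-2-methylphenol
Product: 7 2-hydroxy-5-methoxy-3-methylbenzaldehyde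
Conditions: MgCl2, Et3N, (CH2O)n, MeCN, reflux; then 1 M HCl
Reagents that add atoms: paraformaldehyde (as formaldehyde), C=O
Why: Magnesium-mediated ortho-formylation (Casnati–Skattebøl), in which the magnesium phenoxide delivers formaldehyde to the only free position ortho to the hydroxyl and a second formaldehyde oxidises the benzylic alkoxide by hydride transfer, so a single regioisomer is possible.

Step 4
Reactants: 7 2-hydroxy-5-methoxy-3-methylbenzaldehyde
Product: 8 2,5-dimethoxy-3-methylbenzaldehyde
Conditions: MeI, K2CO3, DMF, rt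
Reagents that add atoms: iodomethane, CI
Why: Williamson O-methylation of the phenoxide, with an aldehyde that has no α-hydrogen and is inert to the base.

Step 5
Reactants: 8 2,5-dimethoxy-3-methylbenzaldehyde
Product: 9 (2,5-dimethoxy-3-methylphenyl)methanol
Conditions: NaBH4, MeOH, 0 °C
Reagents that add atoms: none
Why: Borohydride reduction of an aromatic aldehyde to the benzylic alcohol, leaving the aryl ethers untouched.

Step 6
Reactants: 9 (2,5-dimethoxy-3-methylphenyl)methanol
Product: 10 1-(chloromethyl)-2,5-dimethoxy-3-methylbenzene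
Conditions: SOCl2, CH2Cl2, 0 °C to rt; used without chromatography
Reagents that add atoms: thionyl chloride, O=S(Cl)Cl
Why: Chlorodehydroxylation through the chlorosulfite, which is fast at an electron-rich benzylic carbon; the chloride is used promptly because it hydrolyses easily.

Step 7
Reactants: 5 tert-butyldimethyl{[(4S,5E,9E)-6,10,14-trimethylpentadeca-5,9,13-trien-1-yn-4-yl]oxy}silane; 11 trimethylaluminium; 10 1-(chloromethyl)-2,5-dimethoxy-3-methylbenzene
Product: 13 tert-butyl{[(2E,5S,6E,10E)-1-(2,5-dimethoxy-3-methylphenyl)-3,7,11,15-tetramethylhexadeca-2,6,10,14-tetraen-5-yl]oxy}dimethylsilane, via alkenyldimethylalane 12 (not isolated)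
Conditions: 11 (2.0 equiv), Cp2ZrCl2 (0.25 equiv), ClCH2CH2Cl, 0 °C to rt; volatiles removed in vacuo; then 10, NiCl2(PPh3)2 (5 mol%) reduced with n-BuLi (10 mol%) to zerovalent nickel, THF, 0 °C to rt
Reagents that add atoms: none
Why: Cp2ZrCl2 and Me3Al form a methylzirconium–alane pair that adds CH3 and metal syn across the terminal alkyne of 5, methyl to the internal carbon (future C3') and metal to the terminal carbon (future C2'), and exchange to aluminium gives the (E)-alkenyldimethylalane 12. Zerovalent nickel then inserts into the benzylic C–Cl bond of 10, the alkenyl group passes from aluminium to nickel, and reductive elimination forms C1'–C2' with retention of the alkene geometry. The closest known reaction type is the zirconium-catalysed Negishi carboalumination of terminal alkynes followed by nickel-catalysed coupling of the alkenylalane with benzylic chlorides, as used for prenylated quinones. No ring is closed and no stereocentre is created; C5' has no acidic or ionising pathway under these conditions and should be carried through as S. The step needs chemoselectivity for the alkyne over three trisubstituted alkenes, which do not carboaluminate, and regioselectivity for methyl at the internal carbon, which the zirconocene and the terminal alkyne secure. It also needs 2'E geometry, fixed by syn addition and retentive coupling, while the silyl ether keeps the C5' oxygen from consuming Me3Al and the alkenyl group transfers in preference to methyl.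

Step 8
Reactants: 13 tert-butyl{[(2E,5S,6E,10E)-1-(2,5-dimethoxy-3-methylphenyl)-3,7,11,15-tetramethylhexadeca-2,6,10,14-tetraen-5-yl]oxy}dimethylsilane
Product: 14 (2E,5S,6E,10E)-1-(2,5-dimethoxy-3-methylphenyl)-3,7,11,15-tetramethylhexadeca-2,6,10,14-tetraen-5-ol
Conditions: Bu4NF, THF, 0 °C to rt
Reagents that add atoms: none
Why: Fluoride-induced desilylation driven by Si–F bond formation, which leaves the aryl methyl ethers and alkenes untouched and does not break the carbinol C–O bond, so the S configuration is kept.

Step 9
Reactants: 14 (2E,5S,6E,10E)-1-(2,5-dimethoxy-3-methylphenyl)-3,7,11,15-tetramethylhexadeca-2,6,10,14-tetraen-5-ol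
Product: 15 2-[(2E,5S,6E,10E)-5-hydroxy-3,7,11,15-tetramethylhexadeca-2,6,10,14-tetraen-1-yl]-6-methylcyclohexa-2,5-diene-1,4-dione
Conditions: (NH4)2Ce(NO3)6 (2.5 equiv), MeCN/H2O, 0 °C, short contact time
Reagents that add atoms: water, O
Why: Oxidative demethylation of a para-dimethoxyarene by tetravalent cerium (single-electron oxidation, ipso attack of water, loss of two methanol), in which the electron-rich arene should be oxidised much faster than the isolated alkenes or the secondary alcohol at 0 °C.

Step 10
Reactants: 15 2-[(2E,5S,6E,10E)-5-hydroxy-3,7,11,15-tetramethylhexadeca-2,6,10,14-tetraen-1-yl]-6-methylcyclohexa-2,5-diene-1,4-dione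
Product: 16 2-[(2E,5S,6E,10E)-5-hydroxy-3,7,11,15-tetramethylhexadeca-2,6,10,14-tetraen-1-yl]-6-methylbenzene-1,4-diol (CNP0314458.1)
Conditions: Na2S2O4, H2O/Et2O, rt, under argon
Reagents that add atoms: none
Why: Two-electron reduction of the benzoquinone to the hydroquinone by dithionite in a neutral two-phase system, where nothing else is reducible and exclusion of air and acid should prevent re-oxidation and chroman formation.

**Compound list**

1 | (2E,6E)-farnesal, (2E,6E)-3,7,11-trimethyldodeca-2,6,10-trienal | CC(C)=CCC/C(C)=C/CC/C(C)=C/C=O | starting material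
2 | allenylboronic acid pinacol ester, 4,4,5,5-tetramethyl-2-(propa-1,2-dien-1-yl)-1,3,2-dioxaborolane | C=C=CB1OC(C)(C)C(C)(C)O1 | starting material
3 | O-pinacolboryl ether of 4 (borate ester at the C4 oxygen, S) | CC(C)=CCC/C(C)=C/CC/C(C)=C/[C@@H](OB1OC(C)(C)C(C)(C)O1)CC#C | intermediate
4 | (4S,5E,9E)-6,10,14-trimethylpentadeca-5,9,13-trien-1-yn-4-ol | CC(C)=CCC/C(C)=C/CC/C(C)=C/[C@@H](O)CC#C | intermediate
5 | tert-butyldimethyl{[(4S,5E,9E)-6,10,14-trimethylpentadeca-5,9,13-trien-1-yn-4-yl]oxy}silane | CC(C)=CCC/C(C)=C/CC/C(C)=C/[C@@H](O[Si](C)(C)C(C)(C)C)CC#C | intermediate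
6 | 4-methoxy-2-methylphenol | COc1ccc(O)c(C)c1 | starting material
7 | 2-hydroxy-5-methoxy-3-methylbenzaldehyde | COc1cc(C)c(O)c(C=O)c1 | intermediate
8 | 2,5-dimethoxy-3-methylbenzaldehyde | COc1cc(C)c(OC)c(C=O)c1 | intermediate
9 | (2,5-dimethoxy-3-methylphenyl)methanol | COc1cc(C)c(OC)c(CO)c1 | intermediate
10 | 1-(chloromethyl)-2,5-dimethoxy-3-methylbenzene (2,5-dimethoxy-3-methylbenzyl chloride) | COc1cc(C)c(OC)c(CCl)c1 | intermediate
11 | trimethylaluminium | C[Al](C)C | starting material
12 | dimethyl[(1E,4S,5E,9E)-4-(tert-butyldimethylsilyloxy)-2,6,10,14-tetramethylpentadeca-1,5,9,13-tetraen-1-yl]alane | CC(C)=CCC/C(C)=C/CC/C(C)=C/[C@@H](O[Si](C)(C)C(C)(C)C)C/C(C)=C/[Al](C)C | intermediate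
13 | tert-butyl{[(2E,5S,6E,10E)-1-(2,5-dimethoxy-3-methylphenyl)-3,7,11,15-tetramethylhexadeca-2,6,10,14-tetraen-5-yl]oxy}dimethylsilane | CC(C)=CCC/C(C)=C/CC/C(C)=C/[C@@H](O[Si](C)(C)C(C)(C)C)C/C(C)=C/Cc1cc(OC)cc(C)c1OC | intermediate
14 | (2E,5S,6E,10E)-1-(2,5-dimethoxy-3-methylphenyl)-3,7,11,15-tetramethylhexadeca-2,6,10,14-tetraen-5-ol | CC(C)=CCC/C(C)=C/CC/C(C)=C/[C@@H](O)C/C(C)=C/Cc1cc(OC)cc(C)c1OC | intermediate
15 | 2-[(2E,5S,6E,10E)-5-hydroxy-3,7,11,15-tetramethylhexadeca-2,6,10,14-tetraen-1-yl]-6-methylcyclohexa-2,5-diene-1,4-dione | CC(C)=CCC/C(C)=C/CC/C(C)=C/[C@@H](O)C/C(C)=C/CC1=CC(=O)C=C(C)C1=O | intermediate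
16 | 2-[(2E,5S,6E,10E)-5-hydroxy-3,7,11,15-tetramethylhexadeca-2,6,10,14-tetraen-1-yl]-6-methylbenzene-1,4-diol | CC(C)=CCC/C(C)=C/CC/C(C)=C/[C@@H](O)C/C(C)=C/Cc1cc(O)cc(C)c1O | target

**Step count**

Total: 10 steps. Longest linear sequence: 8 steps (steps 3, 4, 5, 6, 7, 8, 9, 10 from phenol 6); the chain branch (steps 1 and 2) joins at step 7.

**Steps most likely to fail**

1. Step 1. The risk is insufficient facial discrimination with a β,β-disubstituted enal, giving eroded enantiomeric purity, or acid-promoted E/Z isomerisation of the enal before addition. The fallback sets out from 1 and comes back at 5, bypassing steps 1 and 2; it replaces catalyst control by a separable auxiliary-controlled aldol and builds the alkyne by homologation. A tin-mediated Nagao acetate aldol of (R)-3-acetyl-4-isopropyl-1,3-thiazolidine-2-thione with 1 (Sn(OTf)2, divalent tin, N-ethylpiperidine, CH2Cl2, −78 °C) should give the (3S)-aldol adduct F1. The chelated chair model predicts Si-face attack for the (R)-auxiliary, and the minor diastereomer is removed by chromatography. Silylation (TBSOTf, 2,6-lutidine) would give the silyl ether F2. Reduction with i-Bu2AlH at −78 °C cleaves the auxiliary to the β-silyloxy aldehyde F3. Ohira–Bestmann homologation (dimethyl (1-diazo-2-oxopropyl)phosphonate, K2CO3, MeOH) converts F3 into alkyne 5.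

2. Step 7. The risk is reductive homocoupling of the electron-rich benzylic chloride at nickel or transfer of methyl instead of alkenyl from aluminium; a one-pot sequence also gives no chance to purify the alkenyl metal. The fallback sets out from 5 (through alane 12, made as in step 7) and from 10, and comes back at 13; the same two bonds are formed but the coupling polarity is inverted. Iodinolysis of 12 with I2 in THF at −30 °C should give the isolable (E)-vinyl iodide F4. Zinc dust with LiCl in THF inserts into 10 to give the benzylzinc chloride F5. Negishi coupling of F4 with F5 under Pd(PPh3)4 (zerovalent palladium) in THF at rt would give 13 with retention of the 2'E geometry.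

3. Step 9. The risk is ionisation, allylic transposition or oxidation of the free allylic carbinol in the strongly acidic cerium medium. The fallback sets out from 13 and comes back at 16, replacing steps 8–10; the carbinol stays masked during the oxidation. (NH4)2Ce(NO3)6 in MeCN/H2O at 0 °C on 13 should give the silyl-protected quinone F6. Na2S2O4 in H2O/Et2O reduces it to the silyl-protected hydroquinone F7. Bu4NF buffered with AcOH in degassed THF under argon then removes the silyl group to give 16.

**Further compounds**

F1 | step 1 | (R)-3-[(3S,4E,8E)-3-hydroxy-5,9,13-trimethyltetradeca-4,8,12-trienoyl]-4-isopropyl-1,3-thiazolidine-2-thione | CC(C)=CCC/C(C)=C/CC/C(C)=C/[C@@H](O)CC(=O)N1[C@H](C(C)C)CSC1=S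
F2 | step 1 | (R)-3-[(3S,4E,8E)-3-(tert-butyldimethylsilyloxy)-5,9,13-trimethyltetradeca-4,8,12-trienoyl]-4-isopropyl-1,3-thiazolidine-2-thione | CC(C)=CCC/C(C)=C/CC/C(C)=C/[C@@H](O[Si](C)(C)C(C)(C)C)CC(=O)N1[C@H](C(C)C)CSC1=S
F3 | step 1 | (3S,4E,8E)-3-(tert-butyldimethylsilyloxy)-5,9,13-trimethyltetradeca-4,8,12-trienal | CC(C)=CCC/C(C)=C/CC/C(C)=C/[C@@H](O[Si](C)(C)C(C)(C)C)CC=O
F4 | step 7 | tert-butyl{[(1E,4S,5E,9E)-1-iodo-2,6,10,14-tetramethylpentadeca-1,5,9,13-tetraen-4-yl]oxy}dimethylsilane | CC(C)=CCC/C(C)=C/CC/C(C)=C/[C@@H](O[Si](C)(C)C(C)(C)C)C/C(C)=C/I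
F5 | step 7 | (2,5-dimethoxy-3-methylbenzyl)zinc chloride | COc1cc(C)c(OC)c(C[Zn]Cl)c1
F6 | step 9 | 2-[(2E,5S,6E,10E)-5-(tert-butyldimethylsilyloxy)-3,7,11,15-tetramethylhexadeca-2,6,10,14-tetraen-1-yl]-6-methylcyclohexa-2,5-diene-1,4-dione | CC(C)=CCC/C(C)=C/CC/C(C)=C/[C@@H](O[Si](C)(C)C(C)(C)C)C/C(C)=C/CC1=CC(=O)C=C(C)C1=O
F7 | step 9 | 2-[(2E,5S,6E,10E)-5-(tert-butyldimethylsilyloxy)-3,7,11,15-tetramethylhexadeca-2,6,10,14-tetraen-1-yl]-6-methylbenzene-1,4-diol | CC(C)=CCC/C(C)=C/CC/C(C)=C/[C@@H](O[Si](C)(C)C(C)(C)C)C/C(C)=C/Cc1cc(O)cc(C)c1O
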